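## The problem

The target is the 4-hydroxy-3-methoxybenzoate (vanillate) of (1R,3E,8E)-2,2,9-trimethyl-5-methylidenecycloundeca-3,8-dien-1-ol. Ring atoms are numbered C1–C11 as in this name, and C12 is the exocyclic methylene carbon; these locants are used throughout. The carbocycle is eleven-membered, a size at which end-to-end closure is penalised by both entropy and transannular strain. It holds three alkenes whose positions and geometries must be fixed: the E-trisubstituted C8=C9, and the E-disubstituted C3=C4 between the quaternary C2 and C5, conjugated with the exocyclic C5=C12. There is a single stereocentre, C1 (R), neopentylic next to C2; nothing in the molecule can relay it, so it must be set by a reagent, carried unchanged and acylated late despite the hindrance. The 2-substituted 1,3-diene and the 1,5-related alkenes invite acid-induced transannular cyclisation, so late steps must be neutral or basic, and the phenol must be masked during acylation. The enabling feature is twofold. The diene C12=C5–C4=C3 is exactly what a cyclobutene C5=C4–C3–C12 gives on conrotatory opening. With that cyclobutene in place, C9=C8–C7–C6–C5=C4 is a 1,5-diene whose [3,3] retron reconnects C4 to C9 and shrinks the ring to the seven-membered ring C9–C4–C3–C2–C1–C11–C10. In that small ring C9 is a ketone carbon, C4/C3 are the α/β carbons of an enone, C5/C12/C6 are the three carbons of allene and C8/C7 are a vinyl group, so no bond of the large ring has to be made by macrocyclisation.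

## Retrosynthesis

**Ester.** The acyl–O bond at C1 of 18 is cut to give alcohol 13 and 4-acetoxy-3-methoxybenzoic acid 15 (from vanillic acid 14), joined through acid chloride 16 to the acetate-protected ester 17. This is the convergent, last-possible cut. The aryl acetate is far more labile to aminolysis than the hindered neopentylic benzoate, so the final unmasking is selective. The forward reaction must acylate a hindered secondary alcohol.

**Diene.** Alcohol 13 comes from silyl ether 12. In 12 the C3–C12 σ-bond is re-formed, giving the bridged cyclobutene 11. This keeps the sensitive diene latent as an unconjugated cyclobutene through the basic and organometallic steps. It also turns the C3=C4 geometry into a question of torquoselectivity (C2 rotating outward). The forward reaction needs only heat.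

**C9 methyl.** The C9–CH3 bond of 11 is cut to give enol triflate 10 and a methyl nucleophile. C9 thereby becomes an enolate carbon with fixed regio- and stereochemistry (O–C9=C8, ring-E), which is precisely what an oxy-Cope rearrangement delivers; no other cut at C8=C9 gives a precursor whose geometry is dictated by a cyclic transition state.

**C6–C7 (key).** Enol triflate 10 derives from potassium enolate 9, which arises from potassium alkoxide 8 of carbinol 7 by cutting C6–C7 and re-forming C4–C9. Any other ring bond would demand a macrocyclisation. This cut converts the eleven-membered ring into a cis-fused bicyclo[5.2.0]nonane with only a seven-membered ring to build. The forward reaction must be a [3,3] shift through a chair array, so that C8=C9 emerges ring-E.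

**Small-ring functionality.** Carbinol 7 is cut at C8–C9 to ketone 6 and a vinyl nucleophile. Ketone 6 is cut at C4–C5 and C3–C12 to enone 5 and allene ([2+2] photocycloaddition). Both reactions are intermolecular additions to a simple ring and create only transient stereocentres.

**Seven-membered ring and C1.** Enone 5 comes from cycloheptene 4 by oxidation of C9, the only allylic CH2. Cycloheptene 4 comes from diene 3 by ring-closing metathesis at C3=C4, and 3 from alcohol 2 by silylation. Alcohol 2 is cut at C1–C2 to hex-5-enal 1 and a prenyl nucleophile; this asymmetric reverse prenylation creates the quaternary C2 and the only stereocentre in the first step.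

## Roads not taken

**Alternative 1:** (the obvious one) Cut C3=C4 by ring-closing metathesis of the acyclic tetraene A1, tert-butyl{[(4R,7E)-3,3,7-trimethyl-11-methylidenetrideca-1,7,12-trien-4-yl]oxy}dimethylsilane, with a ruthenium alkylidene such as RuCl2(=CHPh)(PCy3)(H2IMes). The eleven-membered ring would be closed last, under reversible conditions that favour oligomers for a strained ring. One partner is a neopentylic vinyl group and the other a diene with two competing alkenes. The C3=C4 geometry would be left to thermodynamics. A1 also needs a separate stereocontrolled synthesis of E-C8=C9, so the run-up is long. The chosen plan makes the large ring by reorganising a seven-membered ring, with no dilution and with both ring alkene geometries fixed by pericyclic transition states.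

**Alternative 2:** Cut C1–C2 by an intramolecular Nozaki–Hiyama–Kishi-type allylation of bromo aldehyde A2, (4E)-9-bromo-4,11-dimethyl-8-methylidenedodeca-4,10-dienal, with CrCl2 (divalent chromium). Ring, quaternary carbon and carbinol would form together. However, the allylchromium is a pentadienyl species that can attack through C2, C4 or C12 (eleven- or nine-membered rings). The configuration at C1 would have to be imposed by a chiral ligand during a macrocyclisation with no substrate bias, so 13 would be obtained at best as a stereoisomer mixture. The chosen plan sets C1 in step 1 with a reagent of predictable facial sense.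

**Alternative 3:** Cut C3=C4 and C5=C12 together by endo-mode ring-closing enyne metathesis of enyne A3, tert-butyl{[(4R,7E)-3,3,7-trimethyldodeca-1,7-dien-11-yn-4-yl]oxy}dimethylsilane. This is the closest rival, since ring and diene form in one step. But eleven members lie at the borderline between exo and endo closure (exo gives a ten-membered 1-vinylcycloalkene). The alkene partner is again neopentylic, nothing controls the C3=C4 geometry, and A3 still needs E-C8=C9 built beforehand. The chosen plan draws the C8=C9 geometry from the same step that makes the ring.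

Key step: step 7

Assumption: the ring-fusion carbons of 6 and 7 (C4 and C3 of the target), the carbinol carbon of 7 (C9) and the bridgehead C3 of 9–11 are carried as diastereomer mixtures, since each becomes sp2 before 12; their SMILES leave these centres open. Locants in the Why lines are target locants.

## Route

Step 1
Reactants: 1 hex-5-enal
Product: 2 (4R)-3,3-dimethylnona-1,8-dien-4-ol
Conditions: 3-methylbuta-1,2-diene, (−)-Ipc2BH [from (+)-α-pinene and BH3·SMe2], THF, −25 °C; then 1, −78 °C; NaOH, H2O2
Reagents that add atoms: 3-methylbuta-1,2-diene CC(C)=C=C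
Why: Reagent-controlled asymmetric allylboration (reverse prenylation): hydroboration of the allene gives the prenylborane, which adds through its γ-carbon in a closed chair transition state and creates the C1–C2 bond, the quaternary C2 and the only stereocentre. The borane from (−)-Ipc2BH is expected to attack the Si face of the aldehyde, which corresponds to (R) at C1; the antipodal borane is equally available should the sense have to be inverted.

Step 2
Reactants: 2 (4R)-3,3-dimethylnona-1,8-dien-4-ol
Product: 3 tert-butyl{[(4R)-3,3-dimethylnona-1,8-dien-4-yl]oxy}dimethylsilane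
Conditions: TBSOTf, 2,6-lutidine, CH2Cl2, 0 °C
Reagents that add atoms: tert-butyldimethylsilyl trifluoromethanesulfonate CC(C)(C)[Si](C)(C)OS(=O)(=O)C(F)(F)F
Why: Silylation of a hindered secondary alcohol with the silyl triflate; the silyl ether tolerates the oxidant, the organometallic reagents, KH and 175 °C used later.

Step 3
Reactants: 3 tert-butyl{[(4R)-3,3-dimethylnona-1,8-dien-4-yl]oxy}dimethylsilane
Product: 4 tert-butyl{[(1R)-2,2-dimethylcyclohept-3-en-1-yl]oxy}dimethylsilane
Conditions: second-generation Grubbs catalyst RuCl2(=CHPh)(PCy3)(H2IMes) (cat.), CH2Cl2, 40 °C, high dilution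
Reagents that add atoms: none
Why: Ring-closing metathesis to a seven-membered ring, driven by loss of ethene; the catalyst loads on the unhindered hexenyl terminus and closes onto the neopentylic vinyl group. C1 is untouched.

Step 4
Reactants: 4 tert-butyl{[(1R)-2,2-dimethylcyclohept-3-en-1-yl]oxy}dimethylsilane
Product: 5 (5R)-5-[(tert-butyldimethylsilyl)oxy]-4,4-dimethylcyclohept-2-en-1-one
Conditions: Rh2(cap)4 (dirhodium tetrakis(caprolactamate), cat.), t-BuOOH, K2CO3, CH2Cl2, rt
Reagents that add atoms: tert-butyl hydroperoxide CC(C)(C)OO
Why: Catalytic allylic C–H oxidation (allyl radical trapped as the mixed peroxide, which collapses to the enone). C9 carries the only allylic hydrogens because the other allylic position is the quaternary C2, and the delocalised radical should be trapped at C9 rather than at C3, which is shielded by C2.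

Step 5
Reactants: 5 (5R)-5-[(tert-butyldimethylsilyl)oxy]-4,4-dimethylcyclohept-2-en-1-one
Product: 6 (5R)-5-[(tert-butyldimethylsilyl)oxy]-6,6-dimethyl-9-methylidenebicyclo[5.2.0]nonan-2-one (cis-fused, both ring-fusion diastereomers)
Conditions: allene (excess), THF, hν (Hg lamp, Pyrex), −78 °C; then DBU (cat.), CH2Cl2, rt
Reagents that add atoms: propa-1,2-diene (allene) C=C=C
Why: Enone–allene [2+2] photocycloaddition: the triplet enone bonds C4 (α) to the central allene carbon C5 and C3 (β) to the terminal carbon C12, the usual regiochemistry of allene with cyclic enones, reinforced here by the bulk of C2 next to C3. The two ring-fusion centres need no control because both become sp2 later; the base only converts any trans-fused adduct into the cis-fused ketone by epimerisation at C4.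

Step 6
Reactants: 6 (5R)-5-[(tert-butyldimethylsilyl)oxy]-6,6-dimethyl-9-methylidenebicyclo[5.2.0]nonan-2-one
Product: 7 (5R)-5-[(tert-butyldimethylsilyl)oxy]-2-ethenyl-6,6-dimethyl-9-methylidenebicyclo[5.2.0]nonan-2-ol (vinyl group trans to the methylene-bearing cyclobutane carbon)
Conditions: vinylmagnesium bromide, CeCl3, THF, −78 °C
Reagents that add atoms: vinylmagnesium bromide C=C[Mg]Br
Why: 1,2-Addition of a weakly basic vinylcerium reagent, which avoids enolisation of the β,γ-unsaturated ketone. Attack on the convex face of the cis-fused bicycle, anti to the cyclobutane, puts the vinyl group trans to C5 and the oxygen cis to it, the arrangement the chair [3,3] array of step 7 requires; the carbinol centre is transient.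

Step 7
Reactants: 7 (5R)-5-[(tert-butyldimethylsilyl)oxy]-2-ethenyl-6,6-dimethyl-9-methylidenebicyclo[5.2.0]nonan-2-ol
Product: 10 (4Z,8R)-8-[(tert-butyldimethylsilyl)oxy]-9,9-dimethylbicyclo[8.1.1]dodeca-1(11),4-dien-5-yl trifluoromethanesulfonate, via potassium alkoxide 8 (not isolated), via potassium enolate 9 (not isolated)
Conditions: KH, 18-crown-6, THF, rt to 50 °C; then PhNTf2, −78 to 0 °C
Reagents that add atoms: N-phenylbis(trifluoromethanesulfonimide) O=S(=O)(N(c1ccccc1)S(=O)(=O)C(F)(F)F)C(F)(F)F
Why: Deprotonation gives alkoxide 8, whose C9–O− weakens the C4–C9 bond; a concerted [3,3] shift through the six-centre array C6=C5–C4–C9–C8=C7 breaks C4–C9 and forms C6–C7, giving enolate 9 with the O–C9=C8 double bond formed regiospecifically. The closest known reaction type is the anionic oxy-Cope four-carbon ring enlargement of 1,2-dialkenylcycloalkanols, including cases in which one alkene is the exocyclic methylene of a fused methylenecyclobutane and a bridged cyclobutene results. The eleven-membered ring is formed by ring expansion of the seven-membered ring (7 to 11), not by end-to-end closure, and the four-membered ring is retained as the cyclobutene C5=C4–C3–C12 bridging it. No new stereocentre is formed; the stereochemical outcome is the C8=C9 geometry, fixed by a chair transition state in which the ring bonds C4–C3 and C9–C10 are pseudo-equatorial. That is possible only with the vinyl group trans to C5 (secured in step 6) and places the enolate oxygen cis to C7, giving the ring-E alkene. The step needs the concerted [3,3] path to win over fragmentation–recombination ([1,3] shift), favoured here by the crown-ether-separated potassium alkoxide at moderate temperature. It also needs O-sulfonylation before any proton transfer can move the enolate, which the aprotic medium and full consumption of 7 before PhNTf2 is added should ensure. The triflate stores the enolate regio- and stereochemistry for step 8.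

Step 8
Reactants: 10 (4Z,8R)-8-[(tert-butyldimethylsilyl)oxy]-9,9-dimethylbicyclo[8.1.1]dodeca-1(11),4-dien-5-yl trifluoromethanesulfonate
Product: 11 tert-butyl{[(4E,8R)-5,9,9-trimethylbicyclo[8.1.1]dodeca-1(11),4-dien-8-yl]oxy}dimethylsilane
Conditions: MeMgBr, Fe(acac)3 (cat.), THF/NMP, −30 to 0 °C
Reagents that add atoms: methylmagnesium bromide C[Mg]Br
Why: Iron-catalysed Kumada-type cross-coupling of an alkenyl triflate with a methyl Grignard reagent, which proceeds with retention of alkene geometry. The methyl group takes the place of the oxygen, so the ring-E enol triflate becomes the E-trisubstituted C8=C9 alkene; the unconjugated cyclobutene and the silyl ether are inert.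

Step 9
Reactants: 11 tert-butyl{[(4E,8R)-5,9,9-trimethylbicyclo[8.1.1]dodeca-1(11),4-dien-8-yl]oxy}dimethylsilane
Product: 12 tert-butyl{[(1R,3E,8E)-2,2,9-trimethyl-5-methylidenecycloundeca-3,8-dien-1-yl]oxy}dimethylsilane
Conditions: toluene (degassed, trace BHT), 175 °C, sealed tube
Reagents that add atoms: none
Why: Thermal conrotatory 4π electrocyclic opening of the cyclobutene C5=C4–C3–C12 cleaves C3–C12 with release of ring strain and unveils the C12=C5–C4=C3 diene. Outward rotation of the C2 substituent on C3 (the usual torquoselectivity of 3-alkylcyclobutenes) gives E-C3=C4, and since C3 becomes sp2 both diastereomers of 11 converge on 12.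

Step 10
Reactants: 12 tert-butyl{[(1R,3E,8E)-2,2,9-trimethyl-5-methylidenecycloundeca-3,8-dien-1-yl]oxy}dimethylsilane
Product: 13 (1R,3E,8E)-2,2,9-trimethyl-5-methylidenecycloundeca-3,8-dien-1-ol
Conditions: Bu4NF, THF, rt to 45 °C
Reagents that add atoms: none
Why: Fluoride-mediated desilylation under basic, non-acidic conditions that leave the diene and the 1,5-diene untouched; the C1–O bond is not broken, so the configuration is retained.

Step 11
Reactants: 14 4-hydroxy-3-methoxybenzoic acid (vanillic acid)
Product: 15 4-acetoxy-3-methoxybenzoic acid
Conditions: Ac2O, pyridine, rt; aqueous work-up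
Reagents that add atoms: acetic anhydride CC(=O)OC(C)=O
Why: Phenol acetylation; any mixed carboxylic anhydride is hydrolysed on work-up, leaving the free acid with the phenol masked.

Step 12
Reactants: 13 (1R,3E,8E)-2,2,9-trimethyl-5-methylidenecycloundeca-3,8-dien-1-ol; 15 4-acetoxy-3-methoxybenzoic acid
Product: 17 (1R,3E,8E)-2,2,9-trimethyl-5-methylidenecycloundeca-3,8-dien-1-yl 4-acetoxy-3-methoxybenzoate, via 4-acetoxy-3-methoxybenzoyl chloride 16 (not isolated)
Conditions: 15, (COCl)2, DMF (cat.), CH2Cl2, 0 °C to rt, evaporate; then 13, Et3N, DMAP, CH2Cl2, 0 to 40 °C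
Reagents that add atoms: none
Why: Acylation of the hindered neopentylic alcohol with an aroyl chloride through the N-acylpyridinium ion (DMAP catalysis). Acylation at oxygen cannot affect the C1 configuration, and the basic medium protects the diene.

Step 13
Reactants: 17 (1R,3E,8E)-2,2,9-trimethyl-5-methylidenecycloundeca-3,8-dien-1-yl 4-acetoxy-3-methoxybenzoate
Product: 18 (1R,3E,8E)-2,2,9-trimethyl-5-methylidenecycloundeca-3,8-dien-1-yl 4-hydroxy-3-methoxybenzoate (CNP0416843.1)
Conditions: pyrrolidine, CH2Cl2, 0 °C to rt
Reagents that add atoms: none
Why: Chemoselective aminolysis of the aryl acetate (phenoxide leaving group), which is far faster than attack on the hindered secondary alkyl benzoate; the diene is not an acceptor for the amine.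

## Compound list

1 | hex-5-enal | C=CCCCC=O | starting material
2 | (4R)-3,3-dimethylnona-1,8-dien-4-ol | C=CC(C)(C)[C@H](O)CCCC=C | intermediate
3 | tert-butyl{[(4R)-3,3-dimethylnona-1,8-dien-4-yl]oxy}dimethylsilane | C=CC(C)(C)[C@H](O[Si](C)(C)C(C)(C)C)CCCC=C | intermediate
4 | tert-butyl{[(1R)-2,2-dimethylcyclohept-3-en-1-yl]oxy}dimethylsilane | C1=CC(C)(C)[C@H](O[Si](C)(C)C(C)(C)C)CCC1 | intermediate
5 | (5R)-5-[(tert-butyldimethylsilyl)oxy]-4,4-dimethylcyclohept-2-en-1-one | O=C1C=CC(C)(C)[C@H](O[Si](C)(C)C(C)(C)C)CC1 | intermediate
6 | (5R)-5-[(tert-butyldimethylsilyl)oxy]-6,6-dimethyl-9-methylidenebicyclo[5.2.0]nonan-2-one (cis-fused, C1/C7 mixture) | O=C1CC[C@@H](O[Si](C)(C)C(C)(C)C)C(C)(C)C2CC(=C)C12 | intermediate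
7 | (5R)-5-[(tert-butyldimethylsilyl)oxy]-2-ethenyl-6,6-dimethyl-9-methylidenebicyclo[5.2.0]nonan-2-ol | C=CC1(O)CC[C@@H](O[Si](C)(C)C(C)(C)C)C(C)(C)C2CC(=C)C12 | intermediate
8 | potassium alkoxide of 7 | C=CC1([O-])CC[C@@H](O[Si](C)(C)C(C)(C)C)C(C)(C)C2CC(=C)C12.[K+] | intermediate (not isolated)
9 | potassium (4Z,8R)-8-[(tert-butyldimethylsilyl)oxy]-9,9-dimethylbicyclo[8.1.1]dodeca-1(11),4-dien-5-olate | [O-]/C1=C\CCC2=CC(C2)C(C)(C)[C@H](O[Si](C)(C)C(C)(C)C)CC1.[K+] | intermediate (not isolated)
10 | (4Z,8R)-8-[(tert-butyldimethylsilyl)oxy]-9,9-dimethylbicyclo[8.1.1]dodeca-1(11),4-dien-5-yl trifluoromethanesulfonate | FC(F)(F)S(=O)(=O)O/C1=C\CCC2=CC(C2)C(C)(C)[C@H](O[Si](C)(C)C(C)(C)C)CC1 | intermediate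
11 | tert-butyl{[(4E,8R)-5,9,9-trimethylbicyclo[8.1.1]dodeca-1(11),4-dien-8-yl]oxy}dimethylsilane | C/C1=C\CCC2=CC(C2)C(C)(C)[C@H](O[Si](C)(C)C(C)(C)C)CC1 | intermediate
12 | tert-butyl{[(1R,3E,8E)-2,2,9-trimethyl-5-methylidenecycloundeca-3,8-dien-1-yl]oxy}dimethylsilane | C=C1/C=C/C(C)(C)[C@H](O[Si](C)(C)C(C)(C)C)CC/C(C)=C/CC1 | intermediate
13 | (1R,3E,8E)-2,2,9-trimethyl-5-methylidenecycloundeca-3,8-dien-1-ol | C=C1/C=C/C(C)(C)[C@H](O)CC/C(C)=C/CC1 | intermediate
14 | 4-hydroxy-3-methoxybenzoic acid (vanillic acid) | COc1cc(C(=O)O)ccc1O | starting material
15 | 4-acetoxy-3-methoxybenzoic acid | COc1cc(C(=O)O)ccc1OC(C)=O | intermediate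
16 | 4-acetoxy-3-methoxybenzoyl chloride | COc1cc(C(=O)Cl)ccc1OC(C)=O | intermediate (not isolated)
17 | (1R,3E,8E)-2,2,9-trimethyl-5-methylidenecycloundeca-3,8-dien-1-yl 4-acetoxy-3-methoxybenzoate | C=C1/C=C/C(C)(C)[C@H](OC(=O)c2ccc(OC(C)=O)c(OC)c2)CC/C(C)=C/CC1 | intermediate
18 | (1R,3E,8E)-2,2,9-trimethyl-5-methylidenecycloundeca-3,8-dien-1-yl 4-hydroxy-3-methoxybenzoate | C=C1/C=C/C(C)(C)[C@H](OC(=O)c2ccc(O)c(OC)c2)CC/C(C)=C/CC1 | target

## Step count and risks

Total steps: 13. Longest linear sequence: 12 (steps 1–10, 12, 13); step 11 is a one-step side branch.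

**Step 7 (key step).** Three processes may interfere. Alkoxide 8 may fragment heterolytically into an enone and an allyl anion stabilised by C5=C6; recombination would give a formal [1,3] shift or loss of geometric control. A boat transition state, or reaction of a minor carbinol epimer, would give the ring-Z enolate. Proton transfer before O-sulfonylation would move the enolate towards C10. The fallback is a neutral variant that sets out from 7 and returns at 12. Carbinol 7 is silylated (Me3SiOTf, Et3N) to the trimethylsilyl ether of 7, F1. Thermolysis of F1 (toluene, 200–220 °C, sealed tube) should effect the siloxy-Cope rearrangement and the cyclobutene opening in one operation, giving the ring-opened C9 trimethylsilyl enol ether F2; this is isolable and stores regio- and stereochemistry without a free enolate. MeLi (THF, 0 °C) then releases the lithium enolate regiospecifically and PhNTf2 converts it into the ring-opened C9 enol triflate F3. Methylation of F3 as in step 8 (MeMgBr, Fe(acac)3) gives 12.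

**Step 5.** The excited seven-membered enone may relax by E/Z isomerisation to the strained trans-enone, which dimerises in competition with capture by allene; some reversed regiochemistry is also possible. The fallback moves the photochemistry to a six-membered enone, which cannot twist; it sets out from 3 and returns at 6. The unhindered terminal alkene of 3 is shifted by one position with RuHCl(CO)(PPh3)3 (the neopentylic vinyl group has no allylic hydrogen) to give tert-butyl{[(4R)-3,3-dimethylnona-1,7-dien-4-yl]oxy}dimethylsilane F4. Ring-closing metathesis with RuCl2(=CHPh)(PCy3)(H2IMes), with loss of propene, gives tert-butyl{[(1R)-2,2-dimethylcyclohex-3-en-1-yl]oxy}dimethylsilane F5. Allylic oxidation as in step 4 gives (5R)-5-[(tert-butyldimethylsilyl)oxy]-4,4-dimethylcyclohex-2-en-1-one F6. Allene photocycloaddition gives (4R)-4-[(tert-butyldimethylsilyl)oxy]-5,5-dimethyl-8-methylidenebicyclo[4.2.0]octan-2-one F7. One-carbon ring enlargement with Me3SiCHN2/AlMe3, with migration of the unsubstituted α-CH2, then gives 6.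

**Step 9.** The bridge may override the outward torquoselectivity, so that C2 rotates inward and a Z-C3=C4 alkene forms. A reversible [3,3] contraction of 11 to a divinylcycloheptane may also run alongside ring opening and erode the C8=C9 geometry. The fallback sets out from 11 and returns at 12. The kinetic mixture from the thermolysis is accepted, and the (3Z)-isomer of 12, F8, is equilibrated with catalytic PhSSPh under irradiation (reversible thiyl radical addition). The E-isomer 12 is expected to be favoured because the Z-form forces the C2 gem-dimethyl group against C5.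

**Step 4.** The delocalised allyl radical may be trapped at C3 instead of C9, giving the transposed enone, or over-oxidation may occur. The fallback replaces the radical pathway by an ene/[2,3]-sigmatropic sequence that returns oxygen to the carbon that lost hydrogen; it sets out from 4 and returns at 5. SeO2 with t-BuOOH (CH2Cl2) gives (5R)-5-[(tert-butyldimethylsilyl)oxy]-4,4-dimethylcyclohept-2-en-1-ol F9, which is oxidised to 5 with MnO2 or Dess–Martin periodinane.

**Step 1.** Facial discrimination may be incomplete with a linear aliphatic aldehyde, or the facial sense may be opposite to that expected. The fallback sets out from scalemic or racemic 2 and returns at 2. Oxidation with Dess–Martin periodinane gives 3,3-dimethylnona-1,8-dien-4-one F10. Corey–Bakshi–Shibata reduction with (S)-Me-CBS and BH3·SMe2 (tertiary versus primary alkyl flanks) is expected to give (R)-2.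

## Further compounds

F1 | step 7 | trimethylsilyl ether of 7 | C=CC1(O[Si](C)(C)C)CC[C@@H](O[Si](C)(C)C(C)(C)C)C(C)(C)C2CC(=C)C12
F2 | step 7 | tert-butyl{[(1R,3E,8Z)-2,2-dimethyl-5-methylidene-9-(trimethylsilyloxy)cycloundeca-3,8-dien-1-yl]oxy}dimethylsilane | C=C1/C=C/C(C)(C)[C@H](O[Si](C)(C)C(C)(C)C)CC/C(O[Si](C)(C)C)=C/CC1
F3 | step 7 | ring-opened C9 enol triflate (12 with OSO2CF3 in place of the C9 methyl group) | C=C1/C=C/C(C)(C)[C@H](O[Si](C)(C)C(C)(C)C)CC/C(OS(=O)(=O)C(F)(F)F)=C/CC1
F4 | step 5 | tert-butyl{[(4R,7E)-3,3-dimethylnona-1,7-dien-4-yl]oxy}dimethylsilane | C=CC(C)(C)[C@H](O[Si](C)(C)C(C)(C)C)CC/C=C/C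
F5 | step 5 | tert-butyl{[(1R)-2,2-dimethylcyclohex-3-en-1-yl]oxy}dimethylsilane | C1=CC(C)(C)[C@H](O[Si](C)(C)C(C)(C)C)CC1
F6 | step 5 | (5R)-5-[(tert-butyldimethylsilyl)oxy]-4,4-dimethylcyclohex-2-en-1-one | O=C1C=CC(C)(C)[C@H](O[Si](C)(C)C(C)(C)C)C1
F7 | step 5 | (4R)-4-[(tert-butyldimethylsilyl)oxy]-5,5-dimethyl-8-methylidenebicyclo[4.2.0]octan-2-one | O=C1C[C@@H](O[Si](C)(C)C(C)(C)C)C(C)(C)C2CC(=C)C12
F8 | step 9 | tert-butyl{[(1R,3Z,8E)-2,2,9-trimethyl-5-methylidenecycloundeca-3,8-dien-1-yl]oxy}dimethylsilane | C=C1/C=C\C(C)(C)[C@H](O[Si](C)(C)C(C)(C)C)CC/C(C)=C/CC1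
F9 | step 4 | (5R)-5-[(tert-butyldimethylsilyl)oxy]-4,4-dimethylcyclohept-2-en-1-ol | OC1C=CC(C)(C)[C@H](O[Si](C)(C)C(C)(C)C)CC1
F10 | step 1 | 3,3-dimethylnona-1,8-dien-4-one | C=CC(C)(C)C(=O)CCCC=C
A1 | alternative 1 | tert-butyl{[(4R,7E)-3,3,7-trimethyl-11-methylidenetrideca-1,7,12-trien-4-yl]oxy}dimethylsilane | C=CC(=C)CC/C=C(C)/CC[C@@H](O[Si](C)(C)C(C)(C)C)C(C)(C)C=C
A2 | alternative 2 | (4E)-9-bromo-4,11-dimethyl-8-methylidenedodeca-4,10-dienal | O=CCC/C(C)=C/CCC(=C)C(Br)C=C(C)C
A3 | alternative 3 | tert-butyl{[(4R,7E)-3,3,7-trimethyldodeca-1,7-dien-11-yn-4-yl]oxy}dimethylsilane | C#CCC/C=C(C)/CC[C@@H](O[Si](C)(C)C(C)(C)C)C(C)(C)C=C
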